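**Retrosynthetic overview**

1. Ring numbering: C1 (C=O), C2 (benzoyl), C3 (C–OH), C4 (prenyl), C5 (C=O), C6 (quaternary; geranyl and prenyl). The enabling feature is that this ring is the keto tautomer of an acylphloroglucinol: C1–C2–C3 is a malonyl unit, C4–C5–C6 is a ketone with an allylated carbon on each side, and without the geranyl group C4 and C6 are equivalent.
2. Kolanone is taken back by O-demethylation at O5 and a catalytic, face-selective dearomative geranylation to the achiral 2,6-dihydroxy-4-methoxy-3,5-diprenylbenzophenone; the only stereocentre (C6) is therefore set late, by the catalyst, on a mirror-symmetric arene.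
3. Removal of the benzoyl group (ortho C-acylation of a phenolate) leads to 5-methoxy-4,6-diprenylresorcinol.
4. Key disconnection: C1–C6 and C3–C4 are cut together ([3+3]). In the forward sense malonyl dichloride is joined to both α-carbons of the methyl enol ether of the symmetric ketone 2,10-dimethylundeca-2,9-dien-6-one, and the product aromatises. This carbocycle is the only ring formed in the route; the phenyl ring is bought with benzoyl chloride.
5. The ketone comes from 6-methylhept-5-en-2-one and prenyl bromide; the geranyl donor comes from geraniol.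

Key step: step 3

The ligand enantiomer of step 6 is chosen to favour the 6R product; the facial sense with this nucleophile cannot be predicted with certainty, so it is found by experiment.

**Step 1**
Reactants: 1 6-methylhept-5-en-2-one (sulcatone); 2 1-bromo-3-methylbut-2-ene (prenyl bromide)
Product: 4 2,10-dimethylundeca-2,9-dien-6-one, via lithium enolate 3 (not isolated)
Conditions: LDA (1.05 equiv), THF, −78 °C; then 2, −78 to 0 °C
Reagents that add atoms: none
Why: Kinetic deprotonation of the methyl ketone by lithium diisopropylamide at −78 °C gives the less substituted enolate, which is C-alkylated by the allylic bromide in an SN2 enolate alkylation; no stereocentre is formed.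

**Step 2**
Reactants: 4 2,10-dimethylundeca-2,9-dien-6-one
Product: 6 6-methoxy-2,10-dimethylundeca-2,5,9-triene (E/Z mixture at the enol ether), via dimethyl ketal 5 (not isolated)
Conditions: HC(OMe)3, cat. TsOH·H2O, rt; Et3N, evaporate; then TMSOTf, iPr2NEt, CH2Cl2, −20 °C to rt
Reagents that add atoms: trimethyl orthoformate, COC(OC)OC
Why: Acid-catalysed ketalisation by the orthoformate, then silyl-triflate-mediated 1,2-elimination of methanol from the ketal (acetal-to-enol-ether conversion), gives the methyl enol ether; because the ketone is symmetric only one constitutional isomer can form, its E/Z ratio is irrelevant for step 3, and no stereocentre is formed.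

**Step 3**
Reactants: 6 6-methoxy-2,10-dimethylundeca-2,5,9-triene; 7 malonyl dichloride
Product: 9 5-methoxy-4,6-bis(3-methylbut-2-en-1-yl)benzene-1,3-diol, via keto acid chloride 8 (not isolated)
Conditions: 7 (1.1 equiv), Et2O, −20 °C to rt; aq. NaHCO3 work-up
Reagents that add atoms: none
Why: One acid chloride of 7 acylates the nucleophilic β-carbon of enol ether 6 (C3–C4 bond) and loss of HCl from the oxocarbenium ion gives the β-methoxy enone 8; its γ-methylene, as the 2-methoxy-dienol tautomer, then attacks the second acid chloride intramolecularly (C1–C6 bond), and loss of HCl followed by enolisation gives the aromatic ring. The closest known reaction type is the Effenberger cyclization, the α,α′-annulation of ketone methyl enol ethers by malonyl dichloride that turns 1-methoxycyclohexenes into bicyclo[3.3.1]nonane-2,4,9-triones. The six-membered carbocycle closes in a 6-(enolendo)-exo-trig mode at the acyl chloride carbon. No stereocentre is formed, since the product is a planar, mirror-symmetric arene. The step needs C- rather than O-acylation in the ring closure: the methyl group keeps the oxygen at C5 blocked as an ether, which disfavours lactonisation to a 2-pyranone, and aromatisation makes the C-closure irreversible. Regiochemistry needs no control because the ketone precursor is symmetric, so both prenyl groups necessarily end up on C4 and C6, flanking C5.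

**Step 4**
Reactants: 9 5-methoxy-4,6-bis(3-methylbut-2-en-1-yl)benzene-1,3-diol; 10 benzoyl chloride
Product: 12 [2,6-dihydroxy-4-methoxy-3,5-bis(3-methylbut-2-en-1-yl)phenyl](phenyl)methanone, via bis(bromomagnesium) phenolate 11 (not isolated)
Conditions: EtMgBr (2.1 equiv), Et2O/toluene, 0 °C to rt; then 10, toluene, rt to 50 °C; aq. NH4Cl
Reagents that add atoms: none
Why: The magnesium bis-phenolate delivers the acid chloride to the only free ring carbon, which lies ortho to both O–Mg groups, through a chelated transition state (ortho-selective Friedel–Crafts-type C-acylation of a metal phenolate), and the non-acidic medium spares the acid-sensitive prenyl groups; no stereocentre is formed.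

**Step 5**
Reactants: 13 geraniol, (2E)-3,7-dimethylocta-2,6-dien-1-ol
Product: 14 (2E)-3,7-dimethylocta-2,6-dien-1-yl methyl carbonate (geranyl methyl carbonate)
Conditions: ClCO2Me, pyridine, CH2Cl2, 0 °C
Reagents that add atoms: methyl chloroformate, COC(Cl)=O
Why: O-Acylation of the primary allylic alcohol by the chloroformate (carbonate formation) leaves the E-alkene untouched; no stereocentre is formed.

**Step 6**
Reactants: 12 [2,6-dihydroxy-4-methoxy-3,5-bis(3-methylbut-2-en-1-yl)phenyl](phenyl)methanone; 14 geranyl methyl carbonate
Product: 15 (6R)-2-benzoyl-6-[(2E)-3,7-dimethylocta-2,6-dien-1-yl]-3-hydroxy-5-methoxy-4,6-bis(3-methylbut-2-en-1-yl)cyclohexa-2,4-dien-1-one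
Conditions: Pd2(dba)3·CHCl3 (2.5 mol %), trans-N,N′-bis[2-(diphenylphosphanyl)benzoyl]cyclohexane-1,2-diamine (7.5 mol %, the enantiomer that gives the 6R configuration), CH2Cl2, 0 °C to rt
Reagents that add atoms: none
Why: In this Tsuji–Trost asymmetric allylic alkylation run as a dearomatisation, zerovalent palladium ionises 14 to a π-geranyl complex and methoxide (after loss of CO2), the phenoxide of 12 attacks the unsubstituted allyl terminus through one of its two equivalent prenyl-bearing ring carbons, and the chiral diamide-bisphosphine ligand selects one of the two enantiotopic faces of that carbon, which sets C6 as R; the new quaternary carbon cannot re-aromatise and the O-methyl group prevents a second alkylation.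

**Step 7**
Reactants: 15 (6R)-2-benzoyl-6-geranyl-3-hydroxy-5-methoxy-4,6-diprenylcyclohexa-2,4-dien-1-one
Product: 16 kolanone, (6R)-6-[(2E)-3,7-dimethylocta-2,6-dien-1-yl]-3-hydroxy-2-[hydroxy(phenyl)methylidene]-4,6-bis(3-methylbut-2-en-1-yl)cyclohex-3-ene-1,5-dione
Conditions: LiCl, DMSO, 110 °C; then aq. HCl
Reagents that add atoms: none
Why: Chloride attacks the methyl group of the vinylogous ester in an SN2 O-demethylation that releases the strongly stabilised β-triketone enolate, protonated on work-up; the quaternary stereocentre carries no hydrogen and is not touched.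

**Compound list**

1 | 6-methylhept-5-en-2-one (sulcatone) | CC(=O)CCC=C(C)C | starting material
2 | 1-bromo-3-methylbut-2-ene (prenyl bromide) | CC(C)=CCBr | starting material
3 | lithium 6-methylhepta-1,5-dien-2-olate | C=C(O[Li])CCC=C(C)C | intermediate
4 | 2,10-dimethylundeca-2,9-dien-6-one | CC(C)=CCCC(=O)CCC=C(C)C | intermediate
5 | 6,6-dimethoxy-2,10-dimethylundeca-2,9-diene | CC(C)=CCCC(OC)(OC)CCC=C(C)C | intermediate
6 | 6-methoxy-2,10-dimethylundeca-2,5,9-triene (E/Z mixture) | CC(C)=CCC=C(OC)CCC=C(C)C | intermediate
7 | malonyl dichloride | ClC(=O)CC(Cl)=O | starting material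
8 | 5-methoxy-9-methyl-4-(3-methylbut-2-en-1-yl)-3-oxodeca-4,8-dienoyl chloride | COC(CCC=C(C)C)=C(CC=C(C)C)C(=O)CC(Cl)=O | intermediate
9 | 5-methoxy-4,6-bis(3-methylbut-2-en-1-yl)benzene-1,3-diol | COc1c(CC=C(C)C)c(O)cc(O)c1CC=C(C)C | intermediate
10 | benzoyl chloride | O=C(Cl)c1ccccc1 | starting material
11 | bis(bromomagnesium) salt of 9 | COc1c(CC=C(C)C)c(O[Mg]Br)cc(O[Mg]Br)c1CC=C(C)C | intermediate
12 | [2,6-dihydroxy-4-methoxy-3,5-bis(3-methylbut-2-en-1-yl)phenyl](phenyl)methanone | COc1c(CC=C(C)C)c(O)c(C(=O)c2ccccc2)c(O)c1CC=C(C)C | intermediate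
13 | geraniol, (2E)-3,7-dimethylocta-2,6-dien-1-ol | CC(C)=CCC/C(C)=C/CO | starting material
14 | (2E)-3,7-dimethylocta-2,6-dien-1-yl methyl carbonate | CC(C)=CCC/C(C)=C/COC(=O)OC | intermediate
15 | (6R)-2-benzoyl-6-[(2E)-3,7-dimethylocta-2,6-dien-1-yl]-3-hydroxy-5-methoxy-4,6-bis(3-methylbut-2-en-1-yl)cyclohexa-2,4-dien-1-one | CC(C)=CCC/C(C)=C/C[C@]1(CC=C(C)C)C(OC)=C(CC=C(C)C)C(O)=C(C(=O)c2ccccc2)C1=O | intermediate
16 | kolanone, (6R)-6-[(2E)-3,7-dimethylocta-2,6-dien-1-yl]-3-hydroxy-2-[hydroxy(phenyl)methylidene]-4,6-bis(3-methylbut-2-en-1-yl)cyclohex-3-ene-1,5-dione | CC(C)=CCC/C(C)=C/C[C@]1(CC=C(C)C)C(=O)C(CC=C(C)C)=C(O)/C(=C(\O)c2ccccc2)C1=O | target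

**Step count and risks**

Total step count: 7. Longest linear sequence: 6 steps (steps 1, 2, 3, 4, 6, 7); step 5 is a one-step side branch.

Steps most likely to fail:

1. Step 6. What may go wrong:
 - insufficient facial discrimination by the catalyst, giving low enantiomeric purity;
 - alkylation at oxygen instead of carbon;
 - E/Z isomerisation within the π-geranyl intermediate;
 - reversible ionisation of the new C–allyl bond, which would erode the configuration or scramble the allyl groups.

 Fallback, setting out from 12 and geraniol 13 and coming back at 15: geraniol 13 is converted by PBr3 (Et2O, 0 °C) into geranyl bromide F1. The sodium salt of 12 (NaOMe, MeOH/toluene, 0 °C) is C-alkylated by F1 in the classical geminal C-alkylation of acylphloroglucinol anions, which should give the racemic methyl ether F2. Preparative chromatography on a chiral stationary phase then separates 15 from its (6S)-enantiomer F3.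

2. Step 3. What may go wrong:
 - ring closure through oxygen instead of carbon, with loss of the O-methyl group and lactonisation to a 4-hydroxy-2-pyranone;
 - hydrolysis of the enol ether by the HCl that is formed;
 - addition of HCl to the prenyl double bonds.

 Fallback, setting out from prenyl bromide 2 and coming back at 12: the aromatic ring is bought instead of built. Commercial 2,4,6-trihydroxybenzophenone F4 is methylated selectively at the non-chelated 4-hydroxyl (Me2SO4, K2CO3, acetone) to cotoin F5. Twofold C-prenylation of F5 with prenyl bromide 2 (aq. KOH, 0 °C) at its two free ring positions gives 12, so that steps 2 to 4 are bypassed.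

3. Step 4. What may go wrong:
 - acylation at oxygen instead of carbon;
 - incomplete conversion at the ring position flanked by two oxygens.

 Fallback, setting out from 9 and coming back at 12: 9 is protected as its bis(methoxymethyl) ether F6 (MOMCl, iPr2NEt, CH2Cl2). Directed ortho-lithiation between the two OMOM groups (n-BuLi, THF, 0 °C) and addition to benzoyl chloride 10 at −78 °C gives the protected ketone F7. HCl in MeOH at rt removes both acetal groups and gives 12.

**Further compounds**

F1 | step 6 | geranyl bromide, (2E)-1-bromo-3,7-dimethylocta-2,6-diene | CC(C)=CCC/C(C)=C/CBr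
F2 | step 6 | racemic 2-benzoyl-6-geranyl-3-hydroxy-5-methoxy-4,6-diprenylcyclohexa-2,4-dien-1-one | CC(C)=CCC/C(C)=C/CC1(CC=C(C)C)C(OC)=C(CC=C(C)C)C(O)=C(C(=O)c2ccccc2)C1=O
F3 | step 6 | (6S)-enantiomer of 15 | CC(C)=CCC/C(C)=C/C[C@@]1(CC=C(C)C)C(OC)=C(CC=C(C)C)C(O)=C(C(=O)c2ccccc2)C1=O
F4 | step 3 | 2,4,6-trihydroxybenzophenone (bought) | O=C(c1ccccc1)c1c(O)cc(O)cc1O
F5 | step 3 | cotoin, (2,6-dihydroxy-4-methoxyphenyl)(phenyl)methanone | COc1cc(O)c(C(=O)c2ccccc2)c(O)c1
F6 | step 4 | 1-methoxy-3,5-bis(methoxymethoxy)-2,6-bis(3-methylbut-2-en-1-yl)benzene | COCOc1cc(OCOC)c(CC=C(C)C)c(OC)c1CC=C(C)C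
F7 | step 4 | [4-methoxy-2,6-bis(methoxymethoxy)-3,5-bis(3-methylbut-2-en-1-yl)phenyl](phenyl)methanone | COCOc1c(C(=O)c2ccccc2)c(OCOC)c(CC=C(C)C)c(OC)c1CC=C(C)C
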